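**Retrosynthetic overview**

1. The aryl C–Br is put in last (bromination para to the free OH); the phenol is carried as its methyl ether.
2. The (E)-bromomethylidene comes from Wittig bromomethylenation of a cyclopentenone C=O, and the ring C=C is then removed with diimide.
3. The cyclopentane is the only ring made (the arene is bought); it is closed by ring-closing metathesis of a vinyl ketone onto a propenyl group, with loss of propene.
4. Key step: an Eschenmoser–Claisen [3,3] rearrangement forms the C1–C2 bond and sets the quaternary carbon and the adjacent CH(CH3) by chirality transfer from an (S)-carbinol.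
5. The (S,E)-allylic alcohol comes from (S)-but-3-yn-2-ol by Sonogashira coupling, trans-hydroalumination/iodination and Negishi methylation.

Assumption: the target SMILES is read as (1R,2R,3E), and reagent 7 is taken as a catalogue item (otherwise made in one operation from N,N-dimethylpropanamide with Me2SO4 then NaOMe).

This route is a paper design; the conditions are standard ones for each reaction type and have not been run.

**Route**

Step 1
Reactants: 1 (S)-but-3-yn-2-ol; 2 1-iodo-2-methoxy-4-methylbenzene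
Product: 3 (2S)-4-(2-methoxy-4-methylphenyl)but-3-yn-2-ol
Conditions: PdCl2(PPh3)2 (2 mol%), CuI (4 mol%), Et3N, THF, rt
Reagents that add atoms: none
Why: Sonogashira coupling of the aryl iodide with the terminal alkyne runs at room temperature and does not touch the carbinol stereocentre brought in with 1.

Step 2
Reactants: 3 (2S)-4-(2-methoxy-4-methylphenyl)but-3-yn-2-ol
Product: 5 (2S,3Z)-4-iodo-4-(2-methoxy-4-methylphenyl)but-3-en-2-ol, via alkenylaluminate 4 (not isolated)
Conditions: Red-Al, THF, 0 °C → rt; EtOAc; then I2, −78 → 0 °C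
Reagents that add atoms: iodine, SMILES II
Why: Alkoxide-directed trans-hydroalumination delivers hydride to the carbon next to the carbinol and aluminium to the aryl-bearing carbon through a five-membered alkenylaluminate, and iodinolysis with retention gives the vinyl iodide with iodine cis to the carbinol carbon (hydroalumination–iodination).

Step 3
Reactants: 5 (2S,3Z)-4-iodo-4-(2-methoxy-4-methylphenyl)but-3-en-2-ol
Product: 6 (2S,3E)-4-(2-methoxy-4-methylphenyl)pent-3-en-2-ol
Conditions: MeZnCl (3 equiv), Pd(PPh3)4 (5 mol%), THF, 50 °C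
Reagents that add atoms: methylzinc chloride, SMILES C[Zn]Cl
Why: Negishi cross-coupling replaces iodine by methyl with retention of alkene geometry, giving the trisubstituted alkene with the aryl group trans to the carbinol carbon.

Step 4
Reactants: 6 (2S,3E)-4-(2-methoxy-4-methylphenyl)pent-3-en-2-ol; 7 1,1-dimethoxy-N,N-dimethylpropan-1-amine
Product: 10 (2R,3R,4E)-3-(2-methoxy-4-methylphenyl)-N,N,2,3-tetramethylhex-4-enamide, via mixed amide acetal 8 (not isolated), via ketene N,O-acetal 9 (not isolated)
Conditions: 7 (4 equiv), xylene, 140 °C, MeOH distilled off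
Reagents that add atoms: none
Why: In this Eschenmoser–Claisen [3,3]-sigmatropic rearrangement the (Z)-ketene N,O-acetal reacts through a chair transition state with the carbinol methyl equatorial, so the (S) C–O stereocentre is transferred suprafacially to the new quaternary carbon (R), the aryl-equatorial/methyl-axial arrangement sets the neighbouring CH(CH3) as R (aryl and that methyl cis in the later ring), and the old stereocentre ends as an (E)-propenyl group.

Step 5
Reactants: 10 (2R,3R,4E)-3-(2-methoxy-4-methylphenyl)-N,N,2,3-tetramethylhex-4-enamide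
Product: 12 (4R,5R,6E)-5-(2-methoxy-4-methylphenyl)-4,5-dimethylocta-1,6-dien-3-one, via lithium hemiaminal alkoxide 11 (not isolated)
Conditions: CH2=CHLi (2.5 equiv), THF, −78 → −20 °C; then cold 1 M HCl
Reagents that add atoms: vinyllithium, SMILES [Li]C=C
Why: Organolithium addition to the tertiary amide (nucleophilic acyl substitution) stops at the tetrahedral lithium hemiaminal alkoxide, which releases the vinyl ketone only on acidic quench, when the dimethylamine is protonated and cannot add back.

Step 6
Reactants: 12 (4R,5R,6E)-5-(2-methoxy-4-methylphenyl)-4,5-dimethylocta-1,6-dien-3-one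
Product: 13 (4R,5R)-4-(2-methoxy-4-methylphenyl)-4,5-dimethylcyclopent-2-en-1-one
Conditions: Grubbs II (5 mol%), CH2Cl2, 40 °C
Reagents that add atoms: none
Why: Ring-closing metathesis between the enone vinyl group and the propenyl group closes the five-membered ring under neutral conditions, expels propene and leaves both ring stereocentres untouched.

Step 7
Reactants: 13 (4R,5R)-4-(2-methoxy-4-methylphenyl)-4,5-dimethylcyclopent-2-en-1-one
Product: 15 1-[(1R,4E,5R)-4-(bromomethylidene)-1,5-dimethylcyclopent-2-en-1-yl]-2-methoxy-4-methylbenzene, via oxaphosphetane 14 (not isolated)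
Conditions: [Ph3PCH2Br]Br, KOtBu, THF, −78 °C; then 13, −78 °C → rt
Reagents that add atoms: (bromomethyl)triphenylphosphonium bromide, SMILES BrC[P+](c1ccccc1)(c1ccccc1)c1ccccc1.[Br-]
Why: Wittig olefination with the bromo ylide adds 1,2 to the enone and should place bromine on the less hindered side, syn to the flat vinylic CH and anti to the CH(CH3) carbon (the E geometry of the target), while the low temperature limits enolisation at the α′ stereocentre.

Step 8
Reactants: 15 1-[(1R,4E,5R)-4-(bromomethylidene)-1,5-dimethylcyclopent-2-en-1-yl]-2-methoxy-4-methylbenzene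
Product: 16 1-[(1R,2R,3E)-3-(bromomethylidene)-1,2-dimethylcyclopentyl]-2-methoxy-4-methylbenzene
Conditions: KO2CN=NCO2K, AcOH, MeOH, 0 °C → rt
Reagents that add atoms: none
Why: Diimide reduction is a concerted syn hydrogen transfer that takes the unhindered cis-disubstituted ring alkene much faster than the trisubstituted bromoalkene and cannot cleave C–Br bonds.

Step 9
Reactants: 16 1-[(1R,2R,3E)-3-(bromomethylidene)-1,2-dimethylcyclopentyl]-2-methoxy-4-methylbenzene
Product: 18 2-[(1R,2R,3E)-3-(bromomethylidene)-1,2-dimethylcyclopentyl]-5-methylphenol, via aryloxydibromoborane 17 (not isolated)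
Conditions: BBr3, CH2Cl2, −78 → 0 °C; then H2O
Reagents that add atoms: none
Why: Lewis-acid cleavage of the aryl methyl ether (BBr3 demethylation) proceeds at low temperature, where the electron-poor bromoalkene is not protonated and neither stereocentre is affected.

Step 10
Reactants: 18 2-[(1R,2R,3E)-3-(bromomethylidene)-1,2-dimethylcyclopentyl]-5-methylphenol
Product: 19 4-bromo-2-[(1R,2R,3E)-3-(bromomethylidene)-1,2-dimethylcyclopentyl]-5-methylphenol
Conditions: NBS (1.0 equiv), MeCN, 0 °C
Reagents that add atoms: N-bromosuccinimide, SMILES BrN1C(=O)CCC1=O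
Why: Electrophilic aromatic bromination of the phenol goes para to OH (ortho to the ring methyl), the least hindered activated position, and the deactivated vinyl bromide is left alone.

**Compound list**

1 | (S)-but-3-yn-2-ol | C[C@H](O)C#C | starting material
2 | 1-iodo-2-methoxy-4-methylbenzene | COc1cc(C)ccc1I | starting material
3 | (2S)-4-(2-methoxy-4-methylphenyl)but-3-yn-2-ol | C[C@H](O)C#Cc1ccc(C)cc1OC | intermediate
4 | sodium alkenyl(alkoxy)bis(2-methoxyethoxy)aluminate, five-membered 1,2-oxaaluminacycle from 3 (Al on the aryl-bearing alkene carbon) | C[C@@H]1O[Al-](OCCOC)(OCCOC)C(c2ccc(C)cc2OC)=C1.[Na+] | intermediate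
5 | (2S,3Z)-4-iodo-4-(2-methoxy-4-methylphenyl)but-3-en-2-ol | C[C@H](O)/C=C(\I)c1ccc(C)cc1OC | intermediate
6 | (2S,3E)-4-(2-methoxy-4-methylphenyl)pent-3-en-2-ol | C[C@H](O)/C=C(\C)c1ccc(C)cc1OC | intermediate
7 | 1,1-dimethoxy-N,N-dimethylpropan-1-amine (N,N-dimethylpropionamide dimethyl acetal) | CCC(OC)(OC)N(C)C | starting material
8 | 1-methoxy-1-{[(2S,3E)-4-(2-methoxy-4-methylphenyl)pent-3-en-2-yl]oxy}-N,N-dimethylpropan-1-amine (mixed amide acetal, epimers at the acetal carbon) | CCC(OC)(O[C@@H](C)/C=C(\C)c1ccc(C)cc1OC)N(C)C | intermediate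
9 | (1Z)-1-{[(2S,3E)-4-(2-methoxy-4-methylphenyl)pent-3-en-2-yl]oxy}-N,N-dimethylprop-1-en-1-amine (ketene N,O-acetal, methyl cis to O) | C/C=C(\O[C@@H](C)/C=C(\C)c1ccc(C)cc1OC)N(C)C | intermediate
10 | (2R,3R,4E)-3-(2-methoxy-4-methylphenyl)-N,N,2,3-tetramethylhex-4-enamide | CN(C)C(=O)[C@H](C)[C@](C)(c1ccc(C)cc1OC)/C=C/C | intermediate
11 | lithium (4R,5R,6E)-3-(dimethylamino)-5-(2-methoxy-4-methylphenyl)-4,5-dimethylocta-1,6-dien-3-olate (C3 epimers) | [Li+].[O-]C(C=C)(N(C)C)[C@H](C)[C@](C)(c1ccc(C)cc1OC)/C=C/C | intermediate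
12 | (4R,5R,6E)-5-(2-methoxy-4-methylphenyl)-4,5-dimethylocta-1,6-dien-3-one | C=CC(=O)[C@H](C)[C@](C)(c1ccc(C)cc1OC)/C=C/C | intermediate
13 | (4R,5R)-4-(2-methoxy-4-methylphenyl)-4,5-dimethylcyclopent-2-en-1-one | O=C1C=C[C@@](C)(c2ccc(C)cc2OC)[C@H]1C | intermediate
14 | spiro-oxaphosphetane from 13 and Ph3P=CHBr (3-bromo-2,2,2-triphenyl-1-oxa-2λ5-phosphaspiro[3.4]oct-5-ene carrying the ring substituents of 13) | BrC1P(c2ccccc2)(c2ccccc2)(c2ccccc2)OC13C=C[C@@](C)(c2ccc(C)cc2OC)[C@H]3C | intermediate
15 | 1-[(1R,4E,5R)-4-(bromomethylidene)-1,5-dimethylcyclopent-2-en-1-yl]-2-methoxy-4-methylbenzene | COc1cc(C)ccc1[C@]1(C)C=C/C(=C\Br)[C@@H]1C | intermediate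
16 | 1-[(1R,2R,3E)-3-(bromomethylidene)-1,2-dimethylcyclopentyl]-2-methoxy-4-methylbenzene | COc1cc(C)ccc1[C@]1(C)CC/C(=C\Br)[C@@H]1C | intermediate
17 | dibromo{2-[(1R,2R,3E)-3-(bromomethylidene)-1,2-dimethylcyclopentyl]-5-methylphenoxy}borane | BrB(Br)Oc1cc(C)ccc1[C@]1(C)CC/C(=C\Br)[C@@H]1C | intermediate
18 | 2-[(1R,2R,3E)-3-(bromomethylidene)-1,2-dimethylcyclopentyl]-5-methylphenol | Cc1ccc([C@]2(C)CC/C(=C\Br)[C@@H]2C)c(O)c1 | intermediate
19 | 4-bromo-2-[(1R,2R,3E)-3-(bromomethylidene)-1,2-dimethylcyclopentyl]-5-methylphenol | Cc1cc(O)c([C@]2(C)CC/C(=C\Br)[C@@H]2C)cc1Br | target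

**Totals**

Total step count: 10. Longest linear sequence: 10 steps (1 → 19).

**Three steps most likely to fail**

Step 4 (Eschenmoser–Claisen). The new quaternary centre is crowded, the mixed acetal of this aryl-conjugated allylic alcohol can ionise and eliminate to a diene, and chair/boat leakage would erode the C2 configuration. The fallback is an Ireland–Claisen through an ester enolate; it sets out from 6 and comes back at 10. Acylation of 6 with propanoyl chloride (pyridine, DMAP) gives (2S,3E)-4-(2-methoxy-4-methylphenyl)pent-3-en-2-yl propanoate F1. LDA in THF at −78 °C followed by Me3SiCl gives the (E)-O-silyl ketene acetal F2, with methyl cis to the allylic oxygen, the same enol geometry as in 9. On warming to room temperature this rearranges to trimethylsilyl (2R,3R,4E)-3-(2-methoxy-4-methylphenyl)-2,3-dimethylhex-4-enoate F3. Aqueous work-up frees (2R,3R,4E)-3-(2-methoxy-4-methylphenyl)-2,3-dimethylhex-4-enoic acid F4, and coupling with dimethylamine (EDC, HOBt) gives 10.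

Step 5 (vinyllithium on a hindered N,N-dimethylamide). Addition may be slow next to the quaternary carbon, and deprotonation at the α-CH would epimerise C2. The fallback replaces direct acyl substitution by reduction, addition and oxidation; it sets out from 10 and comes back at 12. Cp2Zr(H)Cl (THF, rt) reduces the amide to (2R,3R,4E)-3-(2-methoxy-4-methylphenyl)-2,3-dimethylhex-4-enal F5. Vinylmagnesium bromide (THF, −78 °C) gives (4R,5R,6E)-5-(2-methoxy-4-methylphenyl)-4,5-dimethylocta-1,6-dien-3-ol F6 as a C3 epimer mixture, and Dess–Martin periodinane oxidises it to 12.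

Step 7 (Wittig bromomethylenation). The basic ylide can enolise the enone at C5 (the α′ carbon) and erode the aryl/methyl cis relationship, and the E/Z ratio of the bromoalkene is not guaranteed. The fallback is a boron-Wittig olefination followed by stereoretentive bromodeboronation; it sets out from 13 and comes back at 15. LiCH(Bpin)2 (from CH2(Bpin)2 and LiTMP, THF, −78 °C → rt) gives the dienyl boronate 2-[(E)-[(2S,3R)-3-(2-methoxy-4-methylphenyl)-2,3-dimethylcyclopent-4-en-1-ylidene]methyl]-4,4,5,5-tetramethyl-1,3,2-dioxaborolane F7, with boron anti to the branched α-carbon. The spatial arrangement is the same as in 15; the S label is only a CIP priority change. CuBr2 in aqueous methanol replaces boron by bromine with retention and gives 15.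

Further compounds
F1 | step 4 | (2S,3E)-4-(2-methoxy-4-methylphenyl)pent-3-en-2-yl propanoate | CCC(=O)O[C@@H](C)/C=C(\C)c1ccc(C)cc1OC
F2 | step 4 | trimethyl{[(1E)-1-{[(2S,3E)-4-(2-methoxy-4-methylphenyl)pent-3-en-2-yl]oxy}prop-1-en-1-yl]oxy}silane | C/C=C(\O[C@@H](C)/C=C(\C)c1ccc(C)cc1OC)O[Si](C)(C)C
F3 | step 4 | trimethylsilyl (2R,3R,4E)-3-(2-methoxy-4-methylphenyl)-2,3-dimethylhex-4-enoate | C[Si](C)(C)OC(=O)[C@H](C)[C@](C)(c1ccc(C)cc1OC)/C=C/C
F4 | step 4 | (2R,3R,4E)-3-(2-methoxy-4-methylphenyl)-2,3-dimethylhex-4-enoic acid | OC(=O)[C@H](C)[C@](C)(c1ccc(C)cc1OC)/C=C/C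
F5 | step 5 | (2R,3R,4E)-3-(2-methoxy-4-methylphenyl)-2,3-dimethylhex-4-enal | O=C[C@H](C)[C@](C)(c1ccc(C)cc1OC)/C=C/C
F6 | step 5 | (4R,5R,6E)-5-(2-methoxy-4-methylphenyl)-4,5-dimethylocta-1,6-dien-3-ol (C3 epimers) | C=CC(O)[C@H](C)[C@](C)(c1ccc(C)cc1OC)/C=C/C
F7 | step 7 | 2-[(E)-[(2S,3R)-3-(2-methoxy-4-methylphenyl)-2,3-dimethylcyclopent-4-en-1-ylidene]methyl]-4,4,5,5-tetramethyl-1,3,2-dioxaborolane | COc1cc(C)ccc1[C@]1(C)C=C/C(=C\B2OC(C)(C)C(C)(C)O2)[C@@H]1C
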